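**Retrosynthetic overview**

- The target is a ten-membered carbocycle (C1–C10) fused at C7–C8 to an α-(acetoxymethyl)-γ-alkylidene butenolide, O–C12(=O)–C11(C13H2OAc)=C7–C8(=C9)–O.
- Key disconnection: the lactone C11–C12 bond, made by oxidative acetoxy-cyclocarbonylation of a macrocyclic 2,3-allenol. The enabling feature is that the lactone oxygen sits on ring carbon C8, next to the β-carbon C7; C7=C11–C13 is therefore the retron of an exocyclic allene C7=C11=C13H2 beside a C8 carbinol, with CO becoming C12 and acetate landing on C13.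
- The C8=C9 enol-lactone bond and the C10 tertiary alcohol come from E1cB opening of a 9,10-epoxide by the butenolide γ-carbanion; the epoxide (Sharpless) fixes C10.
- The carbocycle is closed at C7–C8 by a chromium-mediated intramolecular allenylation of an epoxy aldehyde by a propargylic chloride. The chain is built from 4-chlorobut-2-ynal by two vinylogous Mukaiyama aldol homologations with C5 dienolates (these set C6, the 3Z alkene and C2).
- Ring order: temporary δ-lactone (locks 3Z), oxirane, ten-membered carbocycle, butenolide; the C6 tiglate goes on last.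

Key step: step 14

Locants (germacrane type): ring carbons C1–C10; C2 bears OAc, C4 the C15 methyl, C6 the tiglate, C8 the lactone oxygen, C10 the OH and the C14 methyl; C11 is the lactone α-carbon, C12 the lactone carbonyl, C13 the CH2OAc carbon.

Assumption: the facial sense of the promoter-controlled vinylogous aldol step (8) is assigned by analogy; if a first run shows the opposite sense, the mirror-image promoter is used with no other change. The ligand enantiomer in step 3 is the one that gives the configuration drawn, as checked in a first run.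

Remark: C8 of 19–22 is written without configuration because both epimers are expected and both converge in step 15.

Step 1
Reactants: 1 4-chlorobut-2-yn-1-ol
Product: 2 4-chlorobut-2-ynal
Conditions: activated MnO2 (10 equiv), CH2Cl2, 25 °C; filtered and used at once
Reagents that add atoms: none
Why: MnO2 oxidation of a propargylic alcohol should stop at the ynal and leave the propargylic chloride untouched.

Step 2
Reactants: 3 methyl 3-methylbut-2-enoate
Product: 5 1-methoxy-3-methyl-1-(trimethylsilyloxy)buta-1,3-diene, via lithium dienolate 4 (not isolated)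
Conditions: lithium diisopropylamide, THF, −78 °C; then Me3SiCl, −78 to 0 °C
Reagents that add atoms: chlorotrimethylsilane, C[Si](C)(C)Cl
Why: Kinetic γ-deprotonation of the senecioate and O-silylation of the cross-conjugated dienolate (silyl ketene acetal formation) should give the diene; its E/Z mixture is inconsequential.

Step 3
Reactants: 2 4-chlorobut-2-ynal; 5 1-methoxy-3-methyl-1-(trimethylsilyloxy)buta-1,3-diene
Product: 7 (6R)-6-(3-chloroprop-1-yn-1-yl)-4-methyl-5,6-dihydro-2H-pyran-2-one, via open-chain copper aldolate 6 (not isolated)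
Conditions: Cu(OTf)2 (10 mol %), Tol-BINAP (11 mol %, its enantiomer chosen for 6R), Bu4N Ph3SiF2 (20 mol %), THF, 0 to 25 °C
Reagents that add atoms: none
Why: In this copper-catalysed asymmetric vinylogous Mukaiyama aldol reaction the Tol-BINAP copper dienolate should add through its γ-carbon to one face of the ynal (ligand control sets C6 as R), and the Z-configured aldolate should lactonise, which locks the later C3=C4 alkene as Z.

Step 4
Reactants: 7 (6R)-6-(3-chloroprop-1-yn-1-yl)-4-methyl-5,6-dihydro-2H-pyran-2-one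
Product: 8 (2Z,5R)-8-chloro-5-hydroxy-N-methoxy-N,3-dimethyloct-2-en-6-ynamide
Conditions: MeNH(OMe)·HCl (3 equiv), AlMe3 (3 equiv), CH2Cl2, 0 to 25 °C
Reagents that add atoms: N,O-dimethylhydroxylamine hydrochloride, CNOC.Cl
Why: Weinreb aminolysis of the lactone by the aluminium amide should open the ring with the Z alkene intact and give an acyl group that can be reduced to the aldehyde level only.

Step 5
Reactants: 8 (2Z,5R)-8-chloro-5-hydroxy-N-methoxy-N,3-dimethyloct-2-en-6-ynamide
Product: 9 (2Z,5R)-8-chloro-N-methoxy-N,3-dimethyl-5-(triethylsilyloxy)oct-2-en-6-ynamide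
Conditions: Et3SiOTf, 2,6-lutidine, CH2Cl2, −78 °C
Reagents that add atoms: triethylsilyl triflate, CC[Si](CC)(CC)OS(=O)(=O)C(F)(F)F
Why: Silylation with a non-nucleophilic base should protect O6 at once, which prevents relactonisation and spares the propargylic chloride.

Step 6
Reactants: 9 (2Z,5R)-8-chloro-N-methoxy-N,3-dimethyl-5-(triethylsilyloxy)oct-2-en-6-ynamide
Product: 10 (2Z,5R)-8-chloro-3-methyl-5-(triethylsilyloxy)oct-2-en-6-ynal
Conditions: i-Bu2AlH (1.2 equiv), THF, −78 °C; Rochelle salt work-up; used without storage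
Reagents that add atoms: none
Why: Weinreb amide reduction proceeds through a chelated tetrahedral intermediate that should release the Z-enal only on work-up; low temperature and neutral work-up guard against Z to E isomerisation.

Step 7
Reactants: 11 3-methylbut-2-enal
Product: 12 (E)-tert-butyldimethyl[(3-methylbuta-1,3-dien-1-yl)oxy]silane
Conditions: t-BuMe2SiOTf, Et3N, Et2O, 0 °C
Reagents that add atoms: tert-butyldimethylsilyl triflate, CC(C)(C)[Si](C)(C)OS(=O)(=O)C(F)(F)F
Why: Soft enolisation (O-silylation, then γ-deprotonation) of prenal should give the 1-silyloxy diene (silyl dienol ether formation).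

Step 8
Reactants: 10 (2Z,5R)-8-chloro-3-methyl-5-(triethylsilyloxy)oct-2-en-6-ynal; 12 (E)-tert-butyldimethyl[(3-methylbuta-1,3-dien-1-yl)oxy]silane
Product: 13 (2E,5R,6Z,9R)-12-chloro-5-hydroxy-3,7-dimethyl-9-(triethylsilyloxy)dodeca-2,6-dien-10-ynal
Conditions: N-tosyl-L-tryptophan-derived B-phenyl oxazaborolidinone (0.5 equiv), i-PrOH (1.1 equiv), EtCN, −78 °C
Reagents that add atoms: none
Why: In this oxazaborolidinone-promoted vinylogous Mukaiyama aldol reaction the boron Lewis acid should bind the enal and shield one face, so that the diene terminus adds to the other face (promoter control sets C2 as R) and the E-enal is regenerated.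

Step 9
Reactants: 13 (2E,5R,6Z,9R)-12-chloro-5-hydroxy-3,7-dimethyl-9-(triethylsilyloxy)dodeca-2,6-dien-10-ynal
Product: 14 (2E,5R,6Z,9R)-5-acetoxy-12-chloro-3,7-dimethyl-9-(triethylsilyloxy)dodeca-2,6-dien-10-ynal
Conditions: Ac2O, pyridine, DMAP (cat.), CH2Cl2, 0 °C
Reagents that add atoms: acetic anhydride, CC(=O)OC(C)=O
Why: Acylation of the only free hydroxyl should install the C2 acetate of the target before any hydride or oxidation step.

Step 10
Reactants: 14 (2E,5R,6Z,9R)-5-acetoxy-12-chloro-3,7-dimethyl-9-(triethylsilyloxy)dodeca-2,6-dien-10-ynal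
Product: 15 (2E,5R,6Z,9R)-5-acetoxy-12-chloro-3,7-dimethyl-9-(triethylsilyloxy)dodeca-2,6-dien-10-yn-1-ol
Conditions: NaBH4, CeCl3·7H2O, MeOH, −20 °C
Reagents that add atoms: none
Why: Luche reduction should reduce the enal 1,2 to the E allylic alcohol without touching the acetate.

Step 11
Reactants: 15 (2E,5R,6Z,9R)-5-acetoxy-12-chloro-3,7-dimethyl-9-(triethylsilyloxy)dodeca-2,6-dien-10-yn-1-ol
Product: 16 (2S,3S,5R,6Z,9R)-5-acetoxy-12-chloro-2,3-epoxy-3,7-dimethyl-9-(triethylsilyloxy)dodec-6-en-10-yn-1-ol
Conditions: Ti(OiPr)4 (10 mol %), L-(+)-diethyl tartrate (12 mol %), t-BuOOH, 4 Å molecular sieves, CH2Cl2, −20 °C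
Reagents that add atoms: tert-butyl hydroperoxide, CC(C)(C)OO
Why: Sharpless asymmetric epoxidation of this geraniol-type E allylic alcohol with L-(+)-tartrate should give the (2S,3S)-epoxide (C9 and C10 of the target numbering, reagent control), while the other alkenes lack a free allylic hydroxyl.

Step 12
Reactants: 16 (2S,3S,5R,6Z,9R)-5-acetoxy-12-chloro-2,3-epoxy-3,7-dimethyl-9-(triethylsilyloxy)dodec-6-en-10-yn-1-ol
Product: 17 (2R,3S,5R,6Z,9R)-5-acetoxy-12-chloro-2,3-epoxy-3,7-dimethyl-9-(triethylsilyloxy)dodec-6-en-10-ynal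
Conditions: Dess–Martin periodinane, NaHCO3, CH2Cl2, 0 to 25 °C; used crude
Reagents that add atoms: none
Why: Buffered Dess–Martin oxidation should give the epoxy aldehyde without epoxide opening; the C2 descriptor changes by priority only.

Step 13
Reactants: 17 (2R,3S,5R,6Z,9R)-5-acetoxy-12-chloro-2,3-epoxy-3,7-dimethyl-9-(triethylsilyloxy)dodec-6-en-10-ynal
Product: 19 (2R,3Z,6R,9S,10S)-2-acetoxy-9,10-epoxy-4,10-dimethyl-6-(triethylsilyloxy)-7-vinylidenecyclodec-3-en-8-ol (both C8 epimers), via propargylchromium dichloride 18 (not isolated)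
Conditions: CrCl2 (8 equiv), THF–DMF 4:1, 25 °C, syringe-pump addition of 17 over 12 h (final 2 mM)
Reagents that add atoms: none
Why: In this intramolecular Nozaki–Hiyama allenylation, divalent chromium should insert into the propargylic C–Cl bond and the γ-substituted propargylchromium should add to the aldehyde through C7 (SE2'), closing the ten-membered ring at C7–C8 and leaving the exocyclic allene; C8 forms as an inconsequential epimer mixture, and the silyl ether on O6 disfavours 1,4-elimination.

Step 14
Reactants: 19 (2R,3Z,6R,9S,10S)-2-acetoxy-9,10-epoxy-4,10-dimethyl-6-(triethylsilyloxy)-7-vinylidenecyclodec-3-en-8-ol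
Product: 22 (2R,3Z,6R,9S,10S)-2,13-diacetoxy-9,10-epoxy-6-(triethylsilyloxy)germacra-3,7(11)-dien-12,8-olide (both C8 epimers), via alkoxycarbonylpalladium acetate 20 (not isolated), via allylpalladium acetate 21 (not isolated)
Conditions: Pd(OAc)2 (10 mol %), 1,4-benzoquinone (2 equiv), LiOAc (3 equiv), AcOH (2 equiv), CO (1 atm), THF, 25 to 40 °C
Reagents that add atoms: carbon monoxide, [C-]#[O+]; acetic acid (acetate, supplied as LiOAc/AcOH), CC(=O)O
Why: Proposed new method: Pd(OAc)2 and the C8 hydroxyl under CO should give alkoxycarbonylpalladium acetate 20 (O8–C12 bond), whose Pd–C12 bond adds syn across the distal C11=C13 π-bond of the allene so that C12 is delivered to the central carbon C11, closing the butenolide by the C11–C12 bond and leaving the 2-acyl-allylpalladium species 21; acetate then attacks the C13 terminus (benzoquinone-assisted), which places the C7=C11 double bond in the ring and releases zerovalent palladium that benzoquinone and AcOH reoxidise. The closest known reaction types are the PdCl2/CuCl2 chlorocyclocarbonylation of 2,3-allenols to 3-(chloromethyl)butenolides and the benzoquinone-mediated acetate capture of allylpalladium acetates in diene 1,4-diacetoxylation; the acetate/benzoquinone variant is proposed because CuCl2 and HCl would open the 9,10-epoxide. The one ring closed is the five-membered lactone, by insertion at the central allene carbon (5-exo with respect to the C11=C13 bond); the two-atom O8–C12 tether on C7 allows no other ring size. No new stereocentre is formed: C8 is untouched (both epimers react) and the geometry of the tetrasubstituted C7=C11 bond is fixed by the ring. The step needs O8 over O6 selectivity and C13 over C7 selectivity in the acetate capture: O6 is blocked as its silyl ether, and C7 is a fully substituted ring carbon whereas attack at C13 gives the conjugated butenolide. Competing 5-endo oxypalladation of the allenol to a 2,5-dihydrofuran should be suppressed under CO, as in the known chloro variant.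

Step 15
Reactants: 22 (2R,3Z,6R,9S,10S)-2,13-diacetoxy-9,10-epoxy-6-(triethylsilyloxy)germacra-3,7(11)-dien-12,8-olide
Product: 24 (2R,3Z,6R,8E,10S)-2,13-diacetoxy-10-hydroxy-6-(triethylsilyloxy)germacra-3,7(11),8-trien-12,8-olide, via furanolate 23 (not isolated)
Conditions: DBU (0.3 equiv), Bu4NOAc (1 equiv), MeCN, 0 to 25 °C
Reagents that add atoms: none
Why: In this E1cB isomerisation, γ-deprotonation at C8 should give the furanolate, which opens the adjacent epoxide at the C9–O bond to form the C8=C9 enol-lactone bond and the C10 tertiary alcohol with C10 unchanged (S, from step 11); the ring enforces the geometry with C7 and C10 cis, both C8 epimers converge, and the acetate buffer returns any C13 acetate lost from the furanolate.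

Step 16
Reactants: 24 (2R,3Z,6R,8E,10S)-2,13-diacetoxy-10-hydroxy-6-(triethylsilyloxy)germacra-3,7(11),8-trien-12,8-olide
Product: 25 (2R,3Z,6R,8E,10S)-2,13-diacetoxy-6,10-dihydroxygermacra-3,7(11),8-trien-12,8-olide
Conditions: HF·pyridine, pyridine, THF, 0 °C
Reagents that add atoms: none
Why: Buffered fluoride desilylation should remove the secondary triethylsilyl ether without ionising the tertiary allylic alcohol or cleaving the acetates.

Step 17
Reactants: 25 (2R,3Z,6R,8E,10S)-2,13-diacetoxy-6,10-dihydroxygermacra-3,7(11),8-trien-12,8-olide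
Product: 26 CNP0166369.1, (2R,3Z,6R,8E,10S)-2,13-diacetoxy-10-hydroxy-6-[(E)-2-methylbut-2-enoyloxy]germacra-3,7(11),8-trien-12,8-olide
Conditions: tigloyl chloride (3 equiv), pyridine, DMAP (0.2 equiv), CH2Cl2, 0 to 25 °C
Reagents that add atoms: tigloyl chloride, C/C=C(\C)C(=O)Cl
Why: DMAP-catalysed acylation should esterify the secondary C6 hydroxyl while the tertiary C10 hydroxyl stays free, and the E acyl group is the stable geometry.

**Compound list**

1 | 4-chlorobut-2-yn-1-ol | OCC#CCCl | starting material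
2 | 4-chlorobut-2-ynal | O=CC#CCCl | intermediate
3 | methyl 3-methylbut-2-enoate | COC(=O)C=C(C)C | starting material
4 | lithium 1-methoxy-3-methylbuta-1,3-dien-1-olate | [Li+].[O-]C(OC)=CC(C)=C | intermediate (not isolated)
5 | 1-methoxy-3-methyl-1-(trimethylsilyloxy)buta-1,3-diene (E/Z mixture) | C=C(C)C=C(OC)O[Si](C)(C)C | intermediate
6 | monovalent copper alkoxide of methyl (2Z,5R)-8-chloro-5-hydroxy-3-methyloct-2-en-6-ynoate (ligand not drawn) | ClCC#C[C@H]([O-])C/C(C)=C\C(=O)OC.[Cu+] | intermediate (not isolated)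
7 | (6R)-6-(3-chloroprop-1-yn-1-yl)-4-methyl-5,6-dihydro-2H-pyran-2-one | CC1=CC(=O)O[C@@H](C#CCCl)C1 | intermediate
8 | (2Z,5R)-8-chloro-5-hydroxy-N-methoxy-N,3-dimethyloct-2-en-6-ynamide | ClCC#C[C@H](O)C/C(C)=C\C(=O)N(C)OC | intermediate
9 | (2Z,5R)-8-chloro-N-methoxy-N,3-dimethyl-5-(triethylsilyloxy)oct-2-en-6-ynamide | ClCC#C[C@H](O[Si](CC)(CC)CC)C/C(C)=C\C(=O)N(C)OC | intermediate
10 | (2Z,5R)-8-chloro-3-methyl-5-(triethylsilyloxy)oct-2-en-6-ynal | ClCC#C[C@H](O[Si](CC)(CC)CC)C/C(C)=C\C=O | intermediate
11 | 3-methylbut-2-enal | CC(C)=CC=O | starting material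
12 | (E)-tert-butyldimethyl[(3-methylbuta-1,3-dien-1-yl)oxy]silane | C=C(C)/C=C/O[Si](C)(C)C(C)(C)C | intermediate
13 | (2E,5R,6Z,9R)-12-chloro-5-hydroxy-3,7-dimethyl-9-(triethylsilyloxy)dodeca-2,6-dien-10-ynal | ClCC#C[C@H](O[Si](CC)(CC)CC)C/C(C)=C\[C@H](O)C/C(C)=C/C=O | intermediate
14 | (2E,5R,6Z,9R)-5-acetoxy-12-chloro-3,7-dimethyl-9-(triethylsilyloxy)dodeca-2,6-dien-10-ynal | ClCC#C[C@H](O[Si](CC)(CC)CC)C/C(C)=C\[C@H](OC(C)=O)C/C(C)=C/C=O | intermediate
15 | (2E,5R,6Z,9R)-5-acetoxy-12-chloro-3,7-dimethyl-9-(triethylsilyloxy)dodeca-2,6-dien-10-yn-1-ol | ClCC#C[C@H](O[Si](CC)(CC)CC)C/C(C)=C\[C@H](OC(C)=O)C/C(C)=C/CO | intermediate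
16 | (2S,3S,5R,6Z,9R)-5-acetoxy-12-chloro-2,3-epoxy-3,7-dimethyl-9-(triethylsilyloxy)dodec-6-en-10-yn-1-ol | ClCC#C[C@H](O[Si](CC)(CC)CC)C/C(C)=C\[C@H](OC(C)=O)C[C@]1(C)O[C@H]1CO | intermediate
17 | (2R,3S,5R,6Z,9R)-5-acetoxy-12-chloro-2,3-epoxy-3,7-dimethyl-9-(triethylsilyloxy)dodec-6-en-10-ynal | ClCC#C[C@H](O[Si](CC)(CC)CC)C/C(C)=C\[C@H](OC(C)=O)C[C@]1(C)O[C@H]1C=O | intermediate
18 | C13 propargylchromium dichloride (trivalent chromium) derived from 17 | Cl[Cr](Cl)CC#C[C@H](O[Si](CC)(CC)CC)C/C(C)=C\[C@H](OC(C)=O)C[C@]1(C)O[C@H]1C=O | intermediate (not isolated)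
19 | (2R,3Z,6R,9S,10S)-2-acetoxy-9,10-epoxy-4,10-dimethyl-6-(triethylsilyloxy)-7-vinylidenecyclodec-3-en-8-ol (both C8 epimers) | C=C=C1[C@H](O[Si](CC)(CC)CC)C/C(C)=C\[C@H](OC(C)=O)C[C@]2(C)O[C@H]2C1O | intermediate
20 | O8-alkoxycarbonylpalladium acetate of 19 (divalent palladium) | C=C=C1[C@H](O[Si](CC)(CC)CC)C/C(C)=C\[C@H](OC(C)=O)C[C@]2(C)O[C@H]2C1OC(=O)[Pd]OC(C)=O | intermediate (not isolated)
21 | C13 allylpalladium acetate of the closed butenolide (divalent palladium, drawn as the σ-allyl form) | CC(=O)O[Pd]CC1=C2[C@H](O[Si](CC)(CC)CC)C/C(C)=C\[C@H](OC(C)=O)C[C@]3(C)O[C@H]3C2OC1=O | intermediate (not isolated)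
22 | (2R,3Z,6R,9S,10S)-2,13-diacetoxy-9,10-epoxy-6-(triethylsilyloxy)germacra-3,7(11)-dien-12,8-olide (both C8 epimers) | CC(=O)OCC1=C2[C@H](O[Si](CC)(CC)CC)C/C(C)=C\[C@H](OC(C)=O)C[C@]3(C)O[C@H]3C2OC1=O | intermediate
23 | furanolate of 22 (DBU-H salt) | CC(=O)OCC1=C([O-])OC2=C1[C@H](O[Si](CC)(CC)CC)C/C(C)=C\[C@H](OC(C)=O)C[C@]3(C)O[C@@H]23.C1CCC2=[NH+]CCCN2CC1 | intermediate (not isolated)
24 | (2R,3Z,6R,8E,10S)-2,13-diacetoxy-10-hydroxy-6-(triethylsilyloxy)germacra-3,7(11),8-trien-12,8-olide | CC[Si](CC)(CC)O[C@@H]1C/C(C)=C\[C@H](OC(C)=O)C[C@](C)(O)/C=C2/OC(=O)C(COC(C)=O)=C21 | intermediate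
25 | (2R,3Z,6R,8E,10S)-2,13-diacetoxy-6,10-dihydroxygermacra-3,7(11),8-trien-12,8-olide | O[C@@H]1C/C(C)=C\[C@H](OC(C)=O)C[C@](C)(O)/C=C2/OC(=O)C(COC(C)=O)=C21 | intermediate
26 | CNP0166369.1, (2R,3Z,6R,8E,10S)-2,13-diacetoxy-10-hydroxy-6-[(E)-2-methylbut-2-enoyloxy]germacra-3,7(11),8-trien-12,8-olide | C/C=C(\C)C(=O)O[C@@H]1C/C(C)=C\[C@H](OC(C)=O)C[C@](C)(O)/C=C2/OC(=O)C(COC(C)=O)=C21 | target

**Step count and risks**

Total steps: 17. Longest linear sequence: 15 (steps 1, 3–6, 8–17).

Steps most likely to fail: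

1. Step 14 (Proposed new method). Possible failures: 5-endo oxypalladation of the allenol in place of alkoxycarbonylation; β-hydride loss from the allylpalladium species before acetate capture; acid-promoted opening of the epoxide. Fallback by known chemistry, setting out from 19: the PdCl2-catalysed chlorocyclocarbonylation of 2,3-allenols (PdCl2 cat., CuCl2, CO 1 atm, THF, NaOAc buffer) would close the same C11–C12 bond and give the 13-chloro butenolide F1. Displacement of the allylic chloride with CsOAc in DMF comes back to the route at 22.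

2. Step 13. Possible failures: oligomerisation outrunning ten-membered ring closure; addition through C13 to a twelve-membered homopropargylic alcohol; 1,4-elimination of the C6 silyloxy group from the organochromium; reductive opening of the epoxy aldehyde by divalent chromium. Fallback (C7–C8 made between two molecules, carbocycle closed later by olefin metathesis at C3=C4), setting out from 2 and 12:
   - Brown methallylboration of 2 (B-methallyldiisopinocampheylborane, antipode giving the R carbinol) would give the homoallylic alcohol F2, silylated with Et3SiOTf to the silyl ether F3.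
   - In parallel, 12 and crotonaldehyde under the conditions of step 8 would give the hydroxy dienal F4. The chemistry of steps 9–12 then leads through the acetate F5, the allylic alcohol F6 and the epoxy alcohol F7 to the epoxy aldehyde F8.
   - CrCl2-mediated allenylation of F8 with F3 would give the open-chain allenol F9, and the conditions of step 14 the open-chain butenolide F10.
   - Ring-closing metathesis (second-generation Hoveyda–Grubbs catalyst, toluene, 80 °C, high dilution, loss of propene) closes the ring and comes back to the route at 22.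

3. Step 15. Possible failure: ejection of the allylic C13 acetate from the furanolate, with consumption of the resulting exocyclic methylene furanone by the amidine base or by oligomerisation, faster than epoxide opening. Fallback, setting out from 22: selective hydrolysis of the primary acetate (Candida antarctica lipase B, pH 7 buffer/acetone) would give the 13-hydroxy butenolide F11, in which the C13 oxygen is no longer a leaving group. DBU in MeCN then effects the epoxide-opening isomerisation to the diol F12, and Ac2O/pyridine acetylates only the primary hydroxyl, which comes back to the route at 24.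

Further compounds

F1 | step 14 | (2R,3Z,6R,9S,10S)-2-acetoxy-13-chloro-9,10-epoxy-6-(triethylsilyloxy)germacra-3,7(11)-dien-12,8-olide (both C8 epimers) | ClCC1=C2[C@H](O[Si](CC)(CC)CC)C/C(C)=C\[C@H](OC(C)=O)C[C@]3(C)O[C@H]3C2OC1=O
F2 | step 13 | (4R)-7-chloro-2-methylhept-1-en-5-yn-4-ol | ClCC#C[C@H](O)CC(C)=C
F3 | step 13 | (4R)-7-chloro-2-methyl-4-(triethylsilyloxy)hept-1-en-5-yne | ClCC#C[C@H](O[Si](CC)(CC)CC)CC(C)=C
F4 | step 13 | (2E,5R,6E)-5-hydroxy-3-methylocta-2,6-dienal | C/C=C/[C@H](O)C/C(C)=C/C=O
F5 | step 13 | (2E,5R,6E)-5-acetoxy-3-methylocta-2,6-dienal | C/C=C/[C@H](OC(C)=O)C/C(C)=C/C=O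
F6 | step 13 | (2E,5R,6E)-5-acetoxy-3-methylocta-2,6-dien-1-ol | C/C=C/[C@H](OC(C)=O)C/C(C)=C/CO
F7 | step 13 | (2S,3S,5R,6E)-5-acetoxy-2,3-epoxy-3-methyloct-6-en-1-ol | C/C=C/[C@H](OC(C)=O)C[C@]1(C)O[C@H]1CO
F8 | step 13 | (2R,3S,5R,6E)-5-acetoxy-2,3-epoxy-3-methyloct-6-enal | C/C=C/[C@H](OC(C)=O)C[C@]1(C)O[C@H]1C=O
F9 | step 13 | open-chain allenol (target locants: 2R-acetoxy, 9S,10S-epoxide, 6R-triethylsilyloxy, C7 vinylidene, C8 hydroxyl as both epimers, C3 propenyl and C4 isopropenyl termini) | C/C=C/[C@H](OC(C)=O)C[C@]1(C)O[C@H]1C(O)C(=C=C)[C@H](O[Si](CC)(CC)CC)CC(C)=C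
F10 | step 13 | open-chain 13-acetoxy butenolide (as F9 with the C8–O–C12(=O)–C11(CH2OAc)=C7 lactone closed) | C/C=C/[C@H](OC(C)=O)C[C@]1(C)O[C@H]1C2OC(=O)C(COC(C)=O)=C2[C@H](O[Si](CC)(CC)CC)CC(C)=C
F11 | step 15 | (2R,3Z,6R,9S,10S)-2-acetoxy-9,10-epoxy-13-hydroxy-6-(triethylsilyloxy)germacra-3,7(11)-dien-12,8-olide (both C8 epimers) | OCC1=C2[C@H](O[Si](CC)(CC)CC)C/C(C)=C\[C@H](OC(C)=O)C[C@]3(C)O[C@H]3C2OC1=O
F12 | step 15 | (2R,3Z,6R,8E,10S)-2-acetoxy-10,13-dihydroxy-6-(triethylsilyloxy)germacra-3,7(11),8-trien-12,8-olide | CC[Si](CC)(CC)O[C@@H]1C/C(C)=C\[C@H](OC(C)=O)C[C@](C)(O)/C=C2/OC(=O)C(CO)=C21
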